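**Retrosynthetic overview**

1. The target is traced back (acid deprotection, double benzoylation, ester reduction) to a methyl cyclohexenecarboxylate that has O3/O4 in a trans-fused butane-2,3-diacetal (1,4-dioxane) ring, O5 as a benzoate and a free C6–OH.
2. Key disconnection C1–C6: an intramolecular Nozaki–Hiyama–Kishi closure of an acyclic Z-alkenyl triflate (C1) onto the C6 aldehyde re-forms the carbocycle, places the alkene at C1=C2 and creates the C6 carbinol centre in one operation.
3. The open chain comes from carbon–carbon cleavage (ozonolysis of the ring C=C) of cheap (−)-shikimic acid, whose three stereocentres become C3, C4 and C5 unchanged; cutting and re-joining the same two carbons moves the alkene to the other side of C1 and brings in the fourth oxygen.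
4. Enabling feature: after cleavage C1 is an α-keto ester ketone flanked only by the ester carbon C7 and the C2 methylene, so it enolises one way and becomes the nucleophilic alkenyl carbon; the dioxane ring across C3–C4 holds the C2 and C5 arms gauche and locks the forming half-chair with C5–OBz axial, which should direct the new C6–OH trans.
5. Ring order: dioxane (temporary, step 1), shikimate carbocycle opened (step 3), target cyclohexene closed (step 5), dioxane removed (step 9).

Key step: step 5

Remark on the chemistry: target locants are used for every compound (C1 carries the exocyclic carbon C7, C2 is the vinylic CH, C3 and C4 are the free carbinols, C5 carries the benzoate, C6 is the carbinol next to C1); these are shikimic acid's own C1, C6, C5, C4, C3 and C2, so in compounds 1 to 4 the ring double bond is C1=C6, and reagents are given with SMILES in the steps and are not numbered.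

**Route**

Step 1
Reactants: 1 (−)-shikimic acid
Product: 3 methyl shikimate O3/O4-butane-2,3-diacetal, via methyl shikimate 2 (not isolated)
Conditions: butane-2,3-dione, HC(OMe)3, camphorsulfonic acid (cat.), MeOH, reflux
Reagents that add atoms: methanol, CO; butane-2,3-dione, CC(=O)C(C)=O; trimethyl orthoformate, COC(OC)OC (water scavenger and possible methoxy donor)
Why: Fischer esterification is followed by thermodynamically controlled butane-2,3-diacetal formation, which should select the trans diol O3/O4 over the cis pair O4/O5 because only the trans diol gives a trans-fused chair dioxane with both methoxy groups axial (double anomeric stabilisation), and this also sets the two acetal centres as S,S while no carbinol centre is touched.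

Step 2
Reactants: 3 methyl shikimate O3/O4-butane-2,3-diacetal
Product: 4 the 5-O-benzoate of 3
Conditions: BzCl, pyridine, DMAP (cat.), CH2Cl2, 0 °C to rt
Reagents that add atoms: benzoyl chloride, O=C(Cl)c1ccccc1
Why: DMAP-catalysed acylation of the only free hydroxyl (C5–OH) installs the ester that masks O5 during the ring remodelling, with no stereocentre affected.

Step 3
Reactants: 4 the 5-O-benzoate of 3
Product: 6 acyclic C1-keto ester C6-aldehyde, via methoxy hydroperoxide 5 (not isolated)
Conditions: O3, CH2Cl2/MeOH 4:1, −78 °C; then Me2S, −78 °C to rt; crude product dried azeotropically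
Reagents that add atoms: ozone, [O-][O+]=O
Why: In this ozonolysis of a trisubstituted enoate the cycloreversion should put the carbonyl oxide on C6 (away from the ester-bearing C1), methanol traps it as hydroperoxide 5 and Me2S reduces it, so the ring C1=C6 bond is cut to the C1 α-keto ester and the C6 aldehyde while C3, C4, C5 and the diacetal (no acetal C–H) stay untouched.

Step 4
Reactants: 6 acyclic C1-keto ester C6-aldehyde
Product: 7 (Z)-enol triflate aldehyde
Conditions: Tf2O, iPr2NEt (added last), CH2Cl2, −78 °C
Reagents that add atoms: trifluoromethanesulfonic anhydride, O=S(=O)(OS(=O)(=O)C(F)(F)F)C(F)(F)F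
Why: In this soft enolisation and O-sulfonylation the C1 ketone can enolise only toward C2, its α-protons are far more acidic than the aldehyde α-proton at C5, and the enolate that keeps the ester trans to the chain should be trapped by Tf2O at −78 °C faster than it can add to the aldehyde or expel O3, giving the Z enol triflate (triflate cis to C3).

Step 5
Reactants: 7 (Z)-enol triflate aldehyde
Product: 9 methyl 5-benzoyloxy-6-hydroxy-3,4-O-diacetal-cyclohex-1-ene-1-carboxylate (5,6-trans), via alkenyl-CrCl2 species 8 (not isolated)
Conditions: CrCl2 (5 equiv), NiCl2 (2 mol%), degassed DMF, 0.01 M, rt; aqueous work-up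
Reagents that add atoms: none
Why: Zerovalent nickel (made from NiCl2 by CrCl2) inserts into the alkenyl C–OTf bond, transmetalation to trivalent chromium gives the alkenyl-CrCl2 species 8 with retention of the Z geometry, and its carbon C1 adds to the C6 aldehyde; this is an intramolecular Nozaki–Hiyama–Kishi reaction, the reaction type used to close alkenyl halide or triflate aldehydes to 2-substituted cyclohex-2-enols. The cyclohexene closes in a 6-exo-trig mode onto the C=O, and only the Z geometry puts the metal on the side of the chain where it can reach the aldehyde. The trans-fused diacetal dioxane holds the arms on C3 and C4 gauche and fixes the forming half-chair so that the C5 benzoate is axial. The new C6 stereocentre should then be set by the aldehyde placing its oxygen pseudoaxial on the face away from the C5–O bond (dipole minimisation with the α-benzoyloxy group and avoidance of A(1,2) strain with the ester on C1), which gives the 5,6-trans alcohol. The step needs chemoselectivity for the aldehyde over the two esters, which organochromium reagents provide because they do not add to esters, and the neutral conditions should leave the α-benzoyloxy aldehyde unepimerised. In one operation the ring is rebuilt with its double bond on the other side of C1 and with the fourth oxygen and its stereocentre in place.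

Step 6
Reactants: 9 methyl 5-benzoyloxy-6-hydroxy-3,4-O-diacetal-cyclohex-1-ene-1-carboxylate
Product: 10 the 6-O-triethylsilyl ether of 9
Conditions: Et3SiOTf, 2,6-lutidine, CH2Cl2, −78 to 0 °C
Reagents that add atoms: triethylsilyl trifluoromethanesulfonate, CC[Si](CC)(CC)OS(=O)(=O)C(F)(F)F
Why: Silylation of the hindered pseudoaxial allylic alcohol with a silyl triflate and a hindered pyridine base is reliable, and the trans-diaxial relation to the C5 benzoate rules out acyl or silyl migration.

Step 7
Reactants: 10 the 6-O-triethylsilyl ether of 9
Product: 11 C7,C5-diol (6-O-TES; 3,4-O-diacetal)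
Conditions: iBu2AlH (6 equiv), CH2Cl2, −78 to −40 °C; aqueous potassium sodium tartrate (KNaC4H4O6)
Reagents that add atoms: none
Why: iBu2AlH should reduce the conjugated methyl ester 1,2 to the allylic alcohol and in the same pot cleave the C5 benzoate reductively, exposing exactly the two hydroxyls that carry benzoates in the target while the silyl ether and the diacetal stay in place.

Step 8
Reactants: 11 C7,C5-diol
Product: 12 the 7-O,5-O-dibenzoate of 11
Conditions: BzCl (3 equiv), pyridine, DMAP, CH2Cl2, 0 °C to rt
Reagents that add atoms: benzoyl chloride, O=C(Cl)c1ccccc1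
Why: DMAP-catalysed double benzoylation of the primary allylic and the axial C5 hydroxyl leaves no regiochemical choice, since every other oxygen is blocked.

Step 9
Reactants: 12 the 7-O,5-O-dibenzoate of 11
Product: 13 target, [(3R,4S,5R,6S)-5-benzoyloxy-3,4,6-trihydroxycyclohex-1-en-1-yl]methyl benzoate
Conditions: CF3CO2H/H2O 9:1, 0 °C to rt, short reaction time
Reagents that add atoms: none
Why: Aqueous trifluoroacetic acid should hydrolyse the diacetal and the triethylsilyl ether in one operation under conditions in which benzoates neither cleave nor migrate at a useful rate, giving the target with all four stereocentres unchanged.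

**Compound list**

1 | (−)-shikimic acid, (3R,4S,5R)-3,4,5-trihydroxycyclohex-1-ene-1-carboxylic acid | OC(=O)C1=C[C@@H](O)[C@@H](O)[C@H](O)C1 | starting material
2 | methyl shikimate (methyl ester of 1, formed in the flask) | COC(=O)C1=C[C@@H](O)[C@@H](O)[C@H](O)C1 | intermediate
3 | methyl shikimate O3/O4-butane-2,3-diacetal: trans diol bridged by a (2S,3S)-2,3-dimethoxybutane-2,3-diyl unit as a trans-fused chair 1,4-dioxane with both OMe axial; C5–OH free; ring alkene C1=C6 | COC(=O)C1=C[C@@H](O)[C@H]2O[C@](C)(OC)[C@@](C)(OC)O[C@@H]2C1 | intermediate
4 | 5-O-benzoate of 3 | COC(=O)C1=C[C@@H](OC(=O)c3ccccc3)[C@H]2O[C@](C)(OC)[C@@](C)(OC)O[C@@H]2C1 | intermediate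
5 | ring-opened methoxy hydroperoxide: C1 α-keto methyl ester, C6 as CH(OMe)OOH (epimers at C6), otherwise as 6 (formed in the flask) | COC(=O)C(=O)C[C@H]1O[C@](C)(OC)[C@@](C)(OC)O[C@@H]1[C@H](OC(=O)c2ccccc2)C(OC)OO | intermediate
6 | acyclic keto ester aldehyde MeO2C–C1(=O)–C2H2–C3H–C4H–C5H(OBz)–C6H=O, O3/O4 in the diacetal dioxane, C3, C4, C5 as in shikimic acid | COC(=O)C(=O)C[C@H]1O[C@](C)(OC)[C@@](C)(OC)O[C@@H]1[C@H](OC(=O)c2ccccc2)C=O | intermediate
7 | (Z)-enol triflate of 6: MeO2C–C1(OTf)=C2H–, triflate cis to C3, aldehyde at C6 | COC(=O)/C(OS(=O)(=O)C(F)(F)F)=C/[C@H]1O[C@](C)(OC)[C@@](C)(OC)O[C@@H]1[C@H](OC(=O)c2ccccc2)C=O | intermediate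
8 | alkenyl-CrCl2 species: trivalent chromium on C1 in place of the triflate, Z (formed in the flask) | COC(=O)/C([Cr](Cl)Cl)=C/[C@H]1O[C@](C)(OC)[C@@](C)(OC)O[C@@H]1[C@H](OC(=O)c2ccccc2)C=O | intermediate
9 | methyl 5-benzoyloxy-6-hydroxy-3,4-O-diacetal-cyclohex-1-ene-1-carboxylate, alkene C1=C2, new centre 6S, 5,6-trans | COC(=O)C1=C[C@H]2O[C@](C)(OC)[C@@](C)(OC)O[C@@H]2[C@H](OC(=O)c3ccccc3)[C@H]1O | intermediate
10 | 6-O-triethylsilyl ether of 9 | COC(=O)C1=C[C@H]2O[C@](C)(OC)[C@@](C)(OC)O[C@@H]2[C@H](OC(=O)c3ccccc3)[C@H]1O[Si](CC)(CC)CC | intermediate
11 | diol: C7 primary allylic alcohol and free C5–OH, 6-O-TES, 3,4-O-diacetal | OCC1=C[C@H]2O[C@](C)(OC)[C@@](C)(OC)O[C@@H]2[C@H](O)[C@H]1O[Si](CC)(CC)CC | intermediate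
12 | 7-O,5-O-dibenzoate of 11 | O=C(OCC1=C[C@H]2O[C@](C)(OC)[C@@](C)(OC)O[C@@H]2[C@H](OC(=O)c3ccccc3)[C@H]1O[Si](CC)(CC)CC)c1ccccc1 | intermediate
13 | [(3R,4S,5R,6S)-5-benzoyloxy-3,4,6-trihydroxycyclohex-1-en-1-yl]methyl benzoate | O=C(OCC1=C[C@@H](O)[C@H](O)[C@H](OC(=O)c2ccccc2)[C@H]1O)c1ccccc1 | target

**Step count and risks**

Total steps: 9. Longest linear sequence: 9 steps, from 1.

Steps most likely to fail:

Step 4. The keto ester enolate may add to the C6 aldehyde (five-membered aldol ring), expel O3 by β-elimination, or epimerise C5 before it is sulfonylated, and Z control may erode. The fallback carries the aldehyde in masked form through the enolisation. It sets out from 6: chemoselective thioacetalisation of the aldehyde (propane-1,3-dithiol, MgBr2·OEt2, CH2Cl2) should give the 1,3-dithiane keto ester F1. Enol triflation, now free to use a stronger base (KN(SiMe3)2, PhNTf2, THF, −78 °C), gives the dithiane (Z)-enol triflate F2. Oxidative dethioacetalisation (PhI(OCOCF3)2, MeCN/H2O, 0 °C) returns to the route at 7.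

Step 5. The addition to the aldehyde may show poor facial selectivity and favour the 5,6-cis alcohol, or the alkenylchromium may be protonated before it closes the ring. The fallback sets the C6 centre by inversion instead of by the addition. It sets out from 7: the closure is run as described and the 5,6-cis alcohol F3 is taken on. Mitsunobu formylation (HCO2H, PPh3, DIAD, THF, 0 °C) inverts C6 without neighbouring-group interference, since the cis benzoate cannot attack from the rear, and gives the 6-O-formate F4. Mild methanolysis (KHCO3, MeOH, 0 °C), which spares the benzoate and the methyl ester, returns to the route at 9.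

Step 3. Ozone may react sluggishly with the electron-poor enoate, and the peroxidic intermediate or the keto aldehyde may decompose during reductive work-up. The fallback cleaves the ring in two stages without peroxides. It sets out from 4: dihydroxylation of the enoate (RuCl3 cat., NaIO4, CeCl3, EtOAc/MeCN/H2O, 0 °C, or OsO4 cat. with N-methylmorpholine N-oxide) should give the cis-1,6-diol F5, expected on the face away from the C5 benzoate, though the face is immaterial. Anhydrous glycol cleavage (Pb(OAc)4, benzene, rt) returns to the route at 6.

**Further compounds**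

F1 | step 4 | 1,3-dithiane (at C6) of keto ester aldehyde 6 | COC(=O)C(=O)C[C@H]1O[C@](C)(OC)[C@@](C)(OC)O[C@@H]1[C@H](OC(=O)c2ccccc2)C2SCCCS2
F2 | step 4 | 1,3-dithiane (at C6) of (Z)-enol triflate 7 | COC(=O)/C(OS(=O)(=O)C(F)(F)F)=C/[C@H]1O[C@](C)(OC)[C@@](C)(OC)O[C@@H]1[C@H](OC(=O)c2ccccc2)C2SCCCS2
F3 | step 5 | C6 epimer of 9 (5,6-cis alcohol) | COC(=O)C1=C[C@H]2O[C@](C)(OC)[C@@](C)(OC)O[C@@H]2[C@H](OC(=O)c3ccccc3)[C@@H]1O
F4 | step 5 | 6-O-formate of 9 (5,6-trans) | COC(=O)C1=C[C@H]2O[C@](C)(OC)[C@@](C)(OC)O[C@@H]2[C@H](OC(=O)c3ccccc3)[C@H]1OC=O
F5 | step 3 | cis-1,6-diol from dihydroxylation of 4 (hydroxyls anti to the C5 benzoate) | COC(=O)[C@@]1(O)[C@H](O)[C@@H](OC(=O)c3ccccc3)[C@H]2O[C@](C)(OC)[C@@](C)(OC)O[C@@H]2C1
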